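The pitfall in repeating these flasks is to read the 1.1 equiv of reagent as cover for the starting material, when that reagent, charged at less than the two substrates together, may be the limiting reagent for both.

common to all: catalyst 0.1 mol%
- grey: starting material 46 mM; reagent 1.1 equiv; second substrate 1 equiv; temperature 75 °C; run made earlier
- red: starting material 31 mM; reagent 1.1 equiv; second substrate 1 equiv; temperature 86 °C; run made earlier
- teal: starting material 69 mM; reagent 1.1 equiv; second substrate 1 equiv; temperature 75 °C; run made earlier
- Monday's: starting material 46 mM (fed, over 2.5 d); reagent 1.10 equiv; second substrate 1.00 equiv; temperature 80 °C; all else is in the flask from the start; the feed brings no volume worth counting; time 3.0 d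
- Tuesday's: starting material 46 mM; reagent 1.10 equiv; second substrate 1.00 equiv; temperature 80 °C; everything together at the start; time 3.0 d
- Wednesday's: starting material 46 mM (in portions, 3, over 2.5 d); reagent 1.10 equiv; second substrate 1.00 equiv; temperature 80 °C; first portion at the start, last at 2.5 d; time 3.0 d
- Friday's: starting material 46 mM; reagent 1.10 equiv (fed, over 2.5 d); second substrate 1.00 equiv; the addition at 40 °C, then warmed to 80 °C; the feed brings no volume worth counting; time 3.0 d

| run | time / d | target / % | side product / % |
|---|---|---|---|
| grey | 0.625 | 29.7 | 14.0 |
| grey | 1.25 | 17.6 | 19.5 |
| grey | 1.67 | 13.7 | 23.9 |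
| grey | 2.50 | 8.0 | 27.4 |
| grey | 3.00 | 5.3 | 28.4 |
| red | 0.333 | 22.6 | 10.4 |
| red | 0.833 | 8.6 | 16.2 |
| red | 1.67 | 5.0 | 21.4 |
| red | 2.50 | 3.5 | 24.5 |
| red | 4.00 | 4.3 | 28.1 |
| teal | 0.625 | 27.1 | 17.9 |
| teal | 1.25 | 15.4 | 27.7 |
| teal | 2.00 | 9.4 | 32.9 |
| teal | 3.00 | 4.6 | 36.9 |
| teal | 4.00 | 3.4 | 39.8 |

(readings scatter by 0.5 percentage points)

1. the flask that comes out highest in share of target in target plus side product, or "all alike" when all lie within 1.5 percentage points (Monday's / Tuesday's / Wednesday's / Friday's / all alike)
2. share of target in target plus side product at the end, Monday's
3. share of target in target plus side product at the end, Tuesday's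
4. share of target in target plus side product at the end, Wednesday's
5. share of target in target plus side product at the end, Friday's

- in percentages every species weighs as the starting material in it: one side product counts as two

Two numbers do not seem to go together: the grey run has reagent for the whole charge, yet its target reads 29.7% at 0.625 d and falls from there. We count back. Between its first and last readings target falls at 0.726 d⁻¹, a half-life of 0.955 d, so the line reaches 46.7% at the start. We call this the burst yield, the part of the charge turned into target before losses. The red run, counted back from its first two readings, gives 43.0%. Neither value is itself a reading: both are estimates from lines counted back through scattered readings, each assuming a single exponential fall. The burst yield from the grey run is still less than the reagent charged, so we take the second substrate to share the reagent.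

We assume that the burst in the grey run was over by its first reading at 0.625 d, and that Monday's burst keeps the same clock; by then Monday's feed has delivered 25.0% of the starting material. With grey's decay over the remaining time, we expect Monday's target below 4.46%. In Wednesday's, the reagent is less than the second substrate plus a third of the charge, so we expect later portions to meet no reagent. We expect Friday's to keep the burst, and its 0.500 d warm, reckoned at grey's rate, to leave 32.5% of target.

The forecast names Friday's, with 52%, 12%, 53% and 68% for Monday's, Tuesday's, Wednesday's and Friday's, holding that “low concentration cuts side product, and late-made target survives”. There our reckoning differs from it.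

The flasks give Friday's, with 13.2%, 11.4%, 21.5% and 57.4% in that order.

    starting material + reagent + catalyst → catalyst + target (k = 425 M⁻² s⁻¹, Ea = 45.0 kJ mol⁻¹)
    second substrate + reagent + catalyst → catalyst + second product (k = 601 M⁻² s⁻¹, Ea = 38.0 kJ mol⁻¹)
    starting material + target → side product (k = 2.24 × 10⁻⁴ M⁻¹ s⁻¹, Ea = 88.0 kJ mol⁻¹)
    target ⇌ isomer of the product (K = 6.82, k = 1.22 × 10⁻⁵ s⁻¹, Ea = 127 kJ mol⁻¹, ΔH = −15.0 kJ mol⁻¹)
    (constants at 80 °C)

The forecast and the flasks part most on Monday's, where 87% of the starting material stands unused at the end. Reagent not found in the second product is what reached the starting material. Tuesday's, with c(second product) at 28.2 mM, gets 48.8% of its charge, beside the grey run's burst yield of 46.7%, while Monday's, at 45.8 mM, gets 10.4%. The neighbour of Tuesday's charged with 110 mM of starting material reaches c(second product) of 67.3 mM, so 48.8% of its charge got reagent, and it ends with side product at 48.2% and a share of target of 4.66%.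

The data were generated by integration on assumed constants.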